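The target is the trimer ECG-(4β→6)-ECG-(4β→8)-ECG. Everything rests on the interflavan bond between C4 of the middle unit's pyran ring and C8 of the lower unit's phloroglucinol A-ring. The key step copies the presumed biosynthesis: a 4-thioether "extension unit" is ionised to the C4 benzylic cation (quinone methide, stabilised by O1, 5-O and 7-O, steered by the neighbouring 3-O-galloyl ester), and the innately nucleophilic C8 of perbenzylated epicatechin gallate captures it, giving the 4β bond and the whole trimer skeleton in one operation. The precursor is a bromine-capped 4→6 dimer carrying a 4β-(2,6-xylylthio) group; all three units come from one perbenzylated ECG, made from (−)-epicatechin and tri-O-benzylgallic acid.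

Key step: step 7

Remark: flavan numbering (O1, C2, C3, C4, A-ring C5 to C8) is used for every unit; all units are 2,3-cis (2R,3R; 2R,3S in the 4-thioether units) and every C4 substituent is 4β (3,4-trans). "Bn7-ECG" stands for 5,7,3',4'-tetra-O-benzyl-(−)-epicatechin 3-O-(3,4,5-tri-O-benzylgallate).

Remark: (−)-epicatechin and 3,4,5-tris(benzyloxy)benzoic acid are taken as commercially available.

Step 1
Reactants: 1 (−)-epicatechin; 2 benzyl bromide
Product: 3 5,7,3',4'-tetra-O-benzyl-(−)-epicatechin (free 3-OH, 2R,3R)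
Conditions: BnBr (4.4 equiv), K2CO3 (5 equiv), DMF, 0 °C → rt, Ar
Reagents that add atoms: benzyl bromide, BrCc1ccccc1
Why: Williamson ether synthesis; carbonate deprotonates only the four phenols, so the secondary 3-OH stays free, and the mild anhydrous base should leave C2 and C3 unchanged (no new stereocentre).

Step 2
Reactants: 3 5,7,3',4'-tetra-O-benzyl-(−)-epicatechin; 4 3,4,5-tris(benzyloxy)benzoic acid
Product: 5 Bn7-ECG (2R,3R)
Conditions: DCC (1.5 equiv), DMAP (0.5 equiv), CH2Cl2, 0 °C → rt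
Reagents that add atoms: 3,4,5-tris(benzyloxy)benzoic acid, OC(=O)c1cc(OCc2ccccc2)c(OCc2ccccc2)c(OCc2ccccc2)c1
Why: Steglich esterification; the DMAP-derived acylpyridinium acylates the axial 3-OH without breaking the C3–O bond, so the 3R configuration is retained (no new stereocentre).

Step 3
Reactants: 5 Bn7-ECG; 6 N-bromosuccinimide
Product: 7 8-bromo-Bn7-ECG
Conditions: NBS (1.0 equiv), CH2Cl2, −78 → 0 °C
Reagents that add atoms: N-bromosuccinimide, O=C1CCC(=O)N1Br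
Why: Electrophilic aromatic bromination of the most electron-rich arene (the 5,7-dialkoxy A-ring) at C8, the position next to O1 that is less hindered than C6 between two benzyloxy groups, as is usual for benzylated (epi)catechins; no new stereocentre.

Step 4
Reactants: 7 8-bromo-Bn7-ECG; 8 2-ethoxyethanol
Product: 9 8-bromo-4β-(2-ethoxyethoxy)-Bn7-ECG (2,3-cis-3,4-trans)
Conditions: DDQ (2 equiv), 2-ethoxyethanol (6 equiv), CH2Cl2, rt
Reagents that add atoms: 2-ethoxyethanol, CCOCCO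
Why: DDQ benzylic oxidation (hydride abstraction from the C4 methylene activated by O1, 5-O and 7-O) and capture of the cation by the alcohol on the β-face, anti to the 3-O-galloyl and 2-aryl groups, should give the 4β-ether; the C8 bromide blocks self-arylation.

Step 5
Reactants: 9 8-bromo-4β-(2-ethoxyethoxy)-Bn7-ECG; 10 2,6-dimethylbenzenethiol
Product: 11 8-bromo-4β-(2,6-dimethylphenylthio)-Bn7-ECG
Conditions: XySH (3 equiv), cat. BF3·OEt2, CH2Cl2, −78 → −30 °C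
Reagents that add atoms: 2,6-dimethylbenzenethiol, Cc1cccc(C)c1S
Why: Lewis acid-mediated SN1 thioetherification; BF3 ionises the 4-alkoxy group and the thiol adds to the cation anti to the participating 3-O-galloyl ester, giving the 4β-thioether, which is inert to hard Lewis acids.

Step 6
Reactants: 9 8-bromo-4β-(2-ethoxyethoxy)-Bn7-ECG; 11 8-bromo-4β-(2,6-dimethylphenylthio)-Bn7-ECG
Product: 12 (8-bromo-Bn7-ECG)-(4β→6)-[8-bromo-4β-(2,6-dimethylphenylthio)-Bn7-ECG]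
Conditions: 11 (3 equiv), cat. BF3·OEt2, 4 Å MS, CH2Cl2, −78 → −20 °C, slow addition of 9
Reagents that add atoms: none
Why: Friedel–Crafts-type flavan-4-yl cation arylation with orthogonal activation; BF3 ionises only the O-leaving group of 9, the 8-bromo cap leaves C6 as the single nucleophilic site of 11, attack anti to the participating 3-O-galloyl of 9 sets the upper C4 as 4β, excess 11 with slow addition of 9 suppresses self-condensation through the free C6 of 9, and the hindered xylyl sulfur should not take up the cation.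

Step 7
Reactants: 12 (8-bromo-Bn7-ECG)-(4β→6)-[8-bromo-4β-(2,6-dimethylphenylthio)-Bn7-ECG]; 5 Bn7-ECG
Product: 13 (8-bromo-Bn7-ECG)-(4β→6)-(8-bromo-Bn7-ECG)-(4β→8)-(Bn7-ECG)
Conditions: 5 (3 equiv), NIS (1.2 equiv), 4 Å MS, CH2Cl2, −78 → −20 °C
Reagents that add atoms: none
Why: NIS iodinates the thioether sulfur of 12, loss of the sulfenyl iodide gives the C4 benzylic cation of the middle unit (a quinone methide-type oxocarbenium stabilised by O1, 5-OBn and 7-OBn and bridged on the α-face by the carbonyl of the 3-O-galloyl ester), and C8 of 5 attacks it and rearomatises by loss of a proton. The closest known reaction type is the soft (thiophilic) activation of flavan 4-thioethers for interflavan bond formation in the orthogonal synthesis of procyanidin oligomers, which itself mirrors biosynthetic chain extension by a C4 carbocation on C8 of the starter unit. No ring is closed. The new stereocentre, C4 of the middle unit, should be 4β under substrate control, because the nucleophile enters anti to the participating 3-O-galloyl group and to the α-oriented 2-aryl group (3,4-trans, 2,4-trans). The step needs C8 over C6 selectivity in 5 (C6 is flanked by two benzyloxy groups, C8 by O1 and one), cross-coupling over self-condensation (the only free A-ring position of 12 lies on a bromine-deactivated ring) and mono-addition (excess 5). Iodination at the soft sulfur should outrun arene iodination at −78 °C.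

Step 8
Reactants: 13 (8-bromo-Bn7-ECG)-(4β→6)-(8-bromo-Bn7-ECG)-(4β→8)-(Bn7-ECG)
Product: 14 epicatechin 3-O-gallate-(4β→6)-epicatechin 3-O-gallate-(4β→8)-epicatechin 3-O-gallate (CNP0183218.1)
Conditions: H2 (1 atm), Pd(OH)2/C, Et3N (2.2 equiv), THF/MeOH/H2O, rt; Sephadex LH-20
Reagents that add atoms: none
Why: Catalytic hydrogenolysis should cleave all 21 benzyl ethers and hydrodebrominate both aryl bromides in one operation, Et3N trapping HBr so that the acid-labile interflavan bonds survive; the gallate esters and all stereocentres are not touched.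

Compound list
1 | (−)-epicatechin | O[C@@H]1Cc2c(O)cc(O)cc2O[C@@H]1c1ccc(O)c(O)c1 | starting material
2 | benzyl bromide | BrCc1ccccc1 | starting material
3 | 5,7,3',4'-tetra-O-benzyl-(−)-epicatechin | O[C@@H]1Cc2c(OCc3ccccc3)cc(OCc3ccccc3)cc2O[C@@H]1c1ccc(OCc2ccccc2)c(OCc2ccccc2)c1 | intermediate
4 | 3,4,5-tris(benzyloxy)benzoic acid | OC(=O)c1cc(OCc2ccccc2)c(OCc2ccccc2)c(OCc2ccccc2)c1 | starting material
5 | Bn7-ECG | O=C(O[C@@H]1Cc2c(OCc3ccccc3)cc(OCc3ccccc3)cc2O[C@@H]1c1ccc(OCc2ccccc2)c(OCc2ccccc2)c1)c1cc(OCc2ccccc2)c(OCc2ccccc2)c(OCc2ccccc2)c1 | intermediate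
6 | N-bromosuccinimide | O=C1CCC(=O)N1Br | starting material
7 | 8-bromo-Bn7-ECG | O=C(O[C@@H]1Cc2c(OCc3ccccc3)cc(OCc3ccccc3)c(Br)c2O[C@@H]1c1ccc(OCc2ccccc2)c(OCc2ccccc2)c1)c1cc(OCc2ccccc2)c(OCc2ccccc2)c(OCc2ccccc2)c1 | intermediate
8 | 2-ethoxyethanol | CCOCCO | starting material
9 | 8-bromo-4β-(2-ethoxyethoxy)-Bn7-ECG | O=C(O[C@@H]1[C@@H](OCCOCC)c2c(OCc3ccccc3)cc(OCc3ccccc3)c(Br)c2O[C@@H]1c1ccc(OCc2ccccc2)c(OCc2ccccc2)c1)c1cc(OCc2ccccc2)c(OCc2ccccc2)c(OCc2ccccc2)c1 | intermediate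
10 | 2,6-dimethylbenzenethiol | Cc1cccc(C)c1S | starting material
11 | 8-bromo-4β-(2,6-dimethylphenylthio)-Bn7-ECG | O=C(O[C@@H]1[C@@H](Sc2c(C)cccc2C)c2c(OCc3ccccc3)cc(OCc3ccccc3)c(Br)c2O[C@@H]1c1ccc(OCc2ccccc2)c(OCc2ccccc2)c1)c1cc(OCc2ccccc2)c(OCc2ccccc2)c(OCc2ccccc2)c1 | intermediate
12 | (8-bromo-Bn7-ECG)-(4β→6)-[8-bromo-4β-(2,6-dimethylphenylthio)-Bn7-ECG] | O=C(O[C@@H]1[C@@H](c2c(OCc4ccccc4)c(Br)c3c(c2OCc4ccccc4)[C@H](Sc4c(C)cccc4C)[C@@H](OC(=O)c4cc(OCc5ccccc5)c(OCc5ccccc5)c(OCc5ccccc5)c4)[C@@H](c4ccc(OCc5ccccc5)c(OCc5ccccc5)c4)O3)c2c(OCc3ccccc3)cc(OCc3ccccc3)c(Br)c2O[C@@H]1c1ccc(OCc2ccccc2)c(OCc2ccccc2)c1)c1cc(OCc2ccccc2)c(OCc2ccccc2)c(OCc2ccccc2)c1 | intermediate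
13 | (8-bromo-Bn7-ECG)-(4β→6)-(8-bromo-Bn7-ECG)-(4β→8)-(Bn7-ECG) | O=C(O[C@@H]1[C@@H](c2c(OCc4ccccc4)c(Br)c3c(c2OCc4ccccc4)[C@H](c4c(OCc6ccccc6)cc(OCc6ccccc6)c5c4O[C@H](c4ccc(OCc6ccccc6)c(OCc6ccccc6)c4)[C@H](OC(=O)c4cc(OCc6ccccc6)c(OCc6ccccc6)c(OCc6ccccc6)c4)C5)[C@@H](OC(=O)c4cc(OCc5ccccc5)c(OCc5ccccc5)c(OCc5ccccc5)c4)[C@@H](c4ccc(OCc5ccccc5)c(OCc5ccccc5)c4)O3)c2c(OCc3ccccc3)cc(OCc3ccccc3)c(Br)c2O[C@@H]1c1ccc(OCc2ccccc2)c(OCc2ccccc2)c1)c1cc(OCc2ccccc2)c(OCc2ccccc2)c(OCc2ccccc2)c1 | intermediate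
14 | epicatechin 3-O-gallate-(4β→6)-epicatechin 3-O-gallate-(4β→8)-epicatechin 3-O-gallate (CNP0183218.1) | O=C(O[C@@H]1[C@@H](c2c(O)cc3c(c2O)[C@H](c2c(O)cc(O)c4c2O[C@H](c2ccc(O)c(O)c2)[C@H](OC(=O)c2cc(O)c(O)c(O)c2)C4)[C@@H](OC(=O)c2cc(O)c(O)c(O)c2)[C@@H](c2ccc(O)c(O)c2)O3)c2c(O)cc(O)cc2O[C@@H]1c1ccc(O)c(O)c1)c1cc(O)c(O)c(O)c1 | target

Total step count: 8. Longest linear sequence: 8 steps (1 → 3 → 5 → 7 → 9 → 11 → 12 → 13 → 14); compounds 9 and 5 re-enter the line convergently in steps 6 and 7.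

Steps most likely to fail

Step 6. Attack at the hindered, bromine-deactivated C6 of 11 may be slow enough that the cation from 9 is consumed by self-condensation through the free C6 of another molecule of 9 or of the product. The fallback removes every competing nucleophilic site from the electrophile. It sets out from 9: a second bromination (NBS, CH2Cl2, 0 °C) should give the doubly capped electrophile 6,8-dibromo-4β-(2-ethoxyethoxy)-Bn7-ECG F1. BF3·OEt2-mediated coupling of F1 with near-equimolar 11 should give the tribromo dimer thioether F2, and NIS-mediated coupling of F2 with 5 the tribromo protected trimer F3. Hydrogenolysis with hydrodebromination of F3 under the conditions of step 8 comes back to the route at 14.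

Step 7. NIS may iodinate the free A-ring of 5 in competition with sulfur activation, the thioether may ionise sluggishly next to the ester, or attack may partly occur through C6. The fallback replaces soft activation of a thioether by hard activation of an oxygen leaving group installed late. It sets out from 9 and 7: BF3·OEt2-mediated coupling at C6 of 7 (excess) should give the sulfur-free dimer (8-bromo-Bn7-ECG)-(4β→6)-(8-bromo-Bn7-ECG) F4. DDQ/2-ethoxyethanol oxidation of its only benzylic methylene (C4 of the lower unit; the interflavan C4 methine is shielded by its two flanking aryl rings) should give the 4β-(2-ethoxyethoxy) dimer F5. Yb(OTf)3-catalysed condensation of F5 with 5, with no electrophilic halogen source present, comes back to the route at 13.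

Step 8. Debenzylation of 21 ethers may stall on the catalyst, and HBr released by hydrodebromination may cleave the interflavan bonds of the free polyphenol or epimerise it. The fallback separates the two reductions. It sets out from 13: radical hydrodebromination (Bu3SnH, cat. AIBN, toluene, 90 °C), to which esters and benzyl ethers are inert, should give the bromine-free protected trimer (Bn7-ECG)-(4β→6)-(Bn7-ECG)-(4β→8)-(Bn7-ECG) F6. Neutral hydrogenolysis of F6 (H2, Pd(OH)2/C, THF/MeOH/H2O) comes back to the route at 14.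

Further compounds
F1 | step 6 | 6,8-dibromo-4β-(2-ethoxyethoxy)-Bn7-ECG | O=C(O[C@@H]1[C@@H](OCCOCC)c2c(OCc3ccccc3)c(Br)c(OCc3ccccc3)c(Br)c2O[C@@H]1c1ccc(OCc2ccccc2)c(OCc2ccccc2)c1)c1cc(OCc2ccccc2)c(OCc2ccccc2)c(OCc2ccccc2)c1
F2 | step 6 | (6,8-dibromo-Bn7-ECG)-(4β→6)-[8-bromo-4β-(2,6-dimethylphenylthio)-Bn7-ECG] | O=C(O[C@@H]1[C@@H](c2c(OCc4ccccc4)c(Br)c3c(c2OCc4ccccc4)[C@H](Sc4c(C)cccc4C)[C@@H](OC(=O)c4cc(OCc5ccccc5)c(OCc5ccccc5)c(OCc5ccccc5)c4)[C@@H](c4ccc(OCc5ccccc5)c(OCc5ccccc5)c4)O3)c2c(OCc3ccccc3)c(Br)c(OCc3ccccc3)c(Br)c2O[C@@H]1c1ccc(OCc2ccccc2)c(OCc2ccccc2)c1)c1cc(OCc2ccccc2)c(OCc2ccccc2)c(OCc2ccccc2)c1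
F3 | step 6 | (6,8-dibromo-Bn7-ECG)-(4β→6)-(8-bromo-Bn7-ECG)-(4β→8)-(Bn7-ECG) | O=C(O[C@@H]1[C@@H](c2c(OCc4ccccc4)c(Br)c3c(c2OCc4ccccc4)[C@H](c4c(OCc6ccccc6)cc(OCc6ccccc6)c5c4O[C@H](c4ccc(OCc6ccccc6)c(OCc6ccccc6)c4)[C@H](OC(=O)c4cc(OCc6ccccc6)c(OCc6ccccc6)c(OCc6ccccc6)c4)C5)[C@@H](OC(=O)c4cc(OCc5ccccc5)c(OCc5ccccc5)c(OCc5ccccc5)c4)[C@@H](c4ccc(OCc5ccccc5)c(OCc5ccccc5)c4)O3)c2c(OCc3ccccc3)c(Br)c(OCc3ccccc3)c(Br)c2O[C@@H]1c1ccc(OCc2ccccc2)c(OCc2ccccc2)c1)c1cc(OCc2ccccc2)c(OCc2ccccc2)c(OCc2ccccc2)c1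
F4 | step 7 | (8-bromo-Bn7-ECG)-(4β→6)-(8-bromo-Bn7-ECG) | O=C(O[C@@H]1[C@@H](c2c(OCc4ccccc4)c(Br)c3c(c2OCc4ccccc4)C[C@@H](OC(=O)c4cc(OCc5ccccc5)c(OCc5ccccc5)c(OCc5ccccc5)c4)[C@@H](c4ccc(OCc5ccccc5)c(OCc5ccccc5)c4)O3)c2c(OCc3ccccc3)cc(OCc3ccccc3)c(Br)c2O[C@@H]1c1ccc(OCc2ccccc2)c(OCc2ccccc2)c1)c1cc(OCc2ccccc2)c(OCc2ccccc2)c(OCc2ccccc2)c1
F5 | step 7 | (8-bromo-Bn7-ECG)-(4β→6)-[8-bromo-4β-(2-ethoxyethoxy)-Bn7-ECG] | O=C(O[C@@H]1[C@@H](c2c(OCc4ccccc4)c(Br)c3c(c2OCc4ccccc4)[C@H](OCCOCC)[C@@H](OC(=O)c4cc(OCc5ccccc5)c(OCc5ccccc5)c(OCc5ccccc5)c4)[C@@H](c4ccc(OCc5ccccc5)c(OCc5ccccc5)c4)O3)c2c(OCc3ccccc3)cc(OCc3ccccc3)c(Br)c2O[C@@H]1c1ccc(OCc2ccccc2)c(OCc2ccccc2)c1)c1cc(OCc2ccccc2)c(OCc2ccccc2)c(OCc2ccccc2)c1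
F6 | step 8 | (Bn7-ECG)-(4β→6)-(Bn7-ECG)-(4β→8)-(Bn7-ECG) | O=C(O[C@@H]1[C@@H](c2c(OCc4ccccc4)cc3c(c2OCc4ccccc4)[C@H](c4c(OCc6ccccc6)cc(OCc6ccccc6)c5c4O[C@H](c4ccc(OCc6ccccc6)c(OCc6ccccc6)c4)[C@H](OC(=O)c4cc(OCc6ccccc6)c(OCc6ccccc6)c(OCc6ccccc6)c4)C5)[C@@H](OC(=O)c4cc(OCc5ccccc5)c(OCc5ccccc5)c(OCc5ccccc5)c4)[C@@H](c4ccc(OCc5ccccc5)c(OCc5ccccc5)c4)O3)c2c(OCc3ccccc3)cc(OCc3ccccc3)cc2O[C@@H]1c1ccc(OCc2ccccc2)c(OCc2ccccc2)c1)c1cc(OCc2ccccc2)c(OCc2ccccc2)c(OCc2ccccc2)c1
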